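**Retrosynthetic overview**

- Feature: the pyran of the chroman is the unit O1–C2–C3–C4 fused to the acylphloroglucinol ring A. C2 carries ring B and is at the aldehyde oxidation level (it is the third formyl carbon of a triformylphloroglucinol), C4 is benzylic to the nucleophilic C4a, and O1 is the oxygen para to the isovaleryl group.
- Last disconnections: the three ring-B phenols from their methyl ethers, and C4–H from a C4 methoxy group left by the annulation.
- Key disconnection: C2–C3 and C4–C4a in one cationic formal [4+2] (oxa-Povarov) of an O-aryl oxocarbenium ion with (E)-1-methoxy-3-methylbut-1-ene. It closes the pyran, the only ring formed in the route, and sets C2 and C3 under a chiral counter-anion.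
- The cation precursor is the O-aryl O-acetyl acetal on the para oxygen of phlorisovalerophenone. Acetate is the nucleofuge because an O-methyl acetal of this acidic acylphenol would ionise by loss of the phenol.
- The enol ether is made as the pure E isomer by a Horner–Wittig sequence, because the trans C2/C3 relationship depends on its geometry.

Key step: step 5

Assumption (chemistry): 2,4,6-trimethoxybenzene-1,3,5-tricarbaldehyde and (methoxymethyl)diphenylphosphine oxide are treated as purchasable, and the antipode of the chiral acid that leads to the 2R series is the one used.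

**Route**

Step 1
Reactants: 1 phloroglucinol; 2 isovaleryl chloride
Product: 3 phlorisovalerophenone
Conditions: AlCl3, PhNO2, rt; then 1 M HCl
Reagents that add atoms: none
Why: Friedel–Crafts C-acylation of the highly activated triol stops after one acyl group because the aluminium chelate of the aryl ketone deactivates the ring.

Step 2
Reactants: 4 2,4,6-trimethoxybenzene-1,3,5-tricarbaldehyde; 3 phlorisovalerophenone
Product: 6 [3,5-dihydroxy-4-(3-methylbutanoyl)phenoxy](3,5-diformyl-2,4,6-trimethoxyphenyl)methyl acetate (racemic at the acetal carbon), via α-bromobenzyl acetate 5 (not isolated)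
Conditions: 4 (3 equiv), AcBr (1 equiv), cat. ZnBr2, CH2Cl2, 0 °C → rt; then added to 3 (1 equiv), i-Pr2NEt, DMF, –20 °C → rt; Et3N-buffered silica, excess 4 recovered
Reagents that add atoms: acetyl bromide, CC(=O)Br
Why: Acetyl bromide adds across one formyl C=O (α-bromoalkyl ester formation, held to one site by the excess of the C3-symmetric trialdehyde), and the α-bromo ester then O-alkylates the para-hydroxyl of 3, the most acidic and least hindered phenol, as α-haloalkyl esters do in acyloxyalkyl ether formation.

Step 3
Reactants: 7 (methoxymethyl)diphenylphosphine oxide; 8 isobutyraldehyde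
Product: 9 (1R*,2S*)-1-(diphenylphosphoryl)-1-methoxy-3-methylbutan-2-ol (racemic)
Conditions: LDA, THF, –78 °C; then 8; aq. NH4Cl; chromatographic separation from the (1R*,2R*) diastereomer
Reagents that add atoms: none
Why: Horner–Wittig addition of the lithiated α-methoxy phosphine oxide to the aldehyde stops at the stable lithium β-hydroxy phosphine oxide, and the separable (1R*,2S*) diastereomer is the one whose syn-elimination gives the E-alkene.

Step 4
Reactants: 9 (1R*,2S*)-1-(diphenylphosphoryl)-1-methoxy-3-methylbutan-2-ol
Product: 10 (E)-1-methoxy-3-methylbut-1-ene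
Conditions: NaH, DMF, 0 → 50 °C; product distilled out of the mixture
Reagents that add atoms: none
Why: Stereospecific syn-elimination of diphenylphosphinate from the sodium alkoxide (Horner–Wittig vinyl ether synthesis) transfers the relative configuration of 9 into the E double bond.

Step 5
Reactants: 6 [3,5-dihydroxy-4-(3-methylbutanoyl)phenoxy](3,5-diformyl-2,4,6-trimethoxyphenyl)methyl acetate; 10 (E)-1-methoxy-3-methylbut-1-ene
Product: 12 1-[(2R,3R)-2-(3,5-diformyl-2,4,6-trimethoxyphenyl)-5,7-dihydroxy-4-methoxy-3-(propan-2-yl)-3,4-dihydro-2H-chromen-6-yl]-3-methylbutan-1-one (2,3-trans; C4 epimers), via O-aryl oxocarbenium ion 11 (not isolated)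
Conditions: confined chiral imidodiphosphorimidate (IDPi) Brønsted acid (5 mol%), 10 (3 equiv), 4 Å MS, CH2Cl2, –78 → –40 °C; Et3N quench
Reagents that add atoms: none
Why: Proposed new method: the chiral acid protonates the acetate carbonyl of 6 and acetic acid departs, because carboxylate is the better nucleofuge and acyloxy the poorer cation donor, so that only the O-aryl oxocarbenium ion 11 forms, as a contact ion pair with the chiral anion; the β-carbon of 10 (the carbon bearing the isopropyl group) adds to the carbenium carbon (new C2–C3 bond), the resulting methoxycarbenium ion at C4 is attacked by the ring-A carbon ortho to the ether oxygen (new C4–C4a bond), and loss of the ring proton returns the acid. The closest known reactions are the Lewis-acid oxa-Povarov annulation of O-aryl oxocarbenium ions with alkenes, the chiral phosphoric acid Povarov reaction of N-aryl imines with vinyl ethers, and imidodiphosphorimidate ion-pair catalysis of oxocarbenium–alkene additions such as the Prins cyclisation. The pyran ring closes by a 6-exo-trig Friedel–Crafts attack of C4a on the C4 oxocarbenium carbon. The trans C2/C3 relationship follows from the E geometry of 10 and of the oxocarbenium ion in the compact approach with the methoxy group endo, which places aryl and isopropyl diequatorial, and the absolute configuration at C2 (and with it C3) is set by the face of 11 that the chiral anion leaves open; C4 forms as a mixture and is removed in step 6. The step needs ionisation on the acetate side (secured by the acyloxy leaving group), reaction of the cation with the enol ether and not with the hindered, doubly ortho-substituted formyl groups or another arene (secured by the excess of the far more nucleophilic enol ether at low temperature), and closure to the 6-acyl chroman only (secured because the ether oxygen is para to the acyl group and its two ortho carbons are equivalent).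

Step 6
Reactants: 12 1-[(2R,3R)-2-(3,5-diformyl-2,4,6-trimethoxyphenyl)-5,7-dihydroxy-4-methoxy-3-(propan-2-yl)-3,4-dihydro-2H-chromen-6-yl]-3-methylbutan-1-one
Product: 13 1-[(2R,3S)-2-(3,5-diformyl-2,4,6-trimethoxyphenyl)-5,7-dihydroxy-3-(propan-2-yl)-3,4-dihydro-2H-chromen-6-yl]-3-methylbutan-1-one
Conditions: Et3SiH (5 equiv), CF3CO2H (10 equiv), CH2Cl2, –40 → 0 °C, short reaction time
Reagents that add atoms: none
Why: Ionic hydrogenation: acid ionises the C4 methyl ether to a benzylic cation stabilised by the ortho and para oxygens of ring A, and silane hydride should trap it at low temperature well before the deactivated carbonyl groups or the C2–O1 bond react, so that C2 and C3 are untouched (the descriptor at C3 changes from R to S only through the priority change at C4).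

Step 7
Reactants: 13 1-[(2R,3S)-2-(3,5-diformyl-2,4,6-trimethoxyphenyl)-5,7-dihydroxy-3-(propan-2-yl)-3,4-dihydro-2H-chromen-6-yl]-3-methylbutan-1-one
Product: 14 5-[(2R,3S)-5,7-dihydroxy-6-(3-methylbutanoyl)-3-(propan-2-yl)-3,4-dihydro-2H-chromen-2-yl]-2,4,6-trihydroxybenzene-1,3-dicarbaldehyde (target)
Conditions: BCl3 (excess), CH2Cl2, –78 → 0 °C; aq. work-up
Reagents that add atoms: none
Why: Boron trichloride cleaves aryl methyl ethers ortho to a carbonyl group through a six-membered boron chelate, and each of the three ring-B methoxy groups is ortho to a formyl group, so the phenols should be freed without touching the chroman stereocentres.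

**Compound list**

1 | phloroglucinol (benzene-1,3,5-triol) | Oc1cc(O)cc(O)c1 | starting material
2 | isovaleryl chloride (3-methylbutanoyl chloride) | CC(C)CC(=O)Cl | starting material
3 | phlorisovalerophenone, 3-methyl-1-(2,4,6-trihydroxyphenyl)butan-1-one | CC(C)CC(=O)c1c(O)cc(O)cc1O | intermediate
4 | 2,4,6-trimethoxybenzene-1,3,5-tricarbaldehyde | COc1c(C=O)c(OC)c(C=O)c(OC)c1C=O | starting material
5 | bromo(3,5-diformyl-2,4,6-trimethoxyphenyl)methyl acetate (racemic, not isolated) | CC(=O)OC(Br)c1c(OC)c(C=O)c(OC)c(C=O)c1OC | intermediate
6 | [3,5-dihydroxy-4-(3-methylbutanoyl)phenoxy](3,5-diformyl-2,4,6-trimethoxyphenyl)methyl acetate (racemic at the acetal carbon) | CC(C)CC(=O)c1c(O)cc(OC(OC(C)=O)c2c(OC)c(C=O)c(OC)c(C=O)c2OC)cc1O | intermediate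
7 | (methoxymethyl)diphenylphosphine oxide | COCP(=O)(c1ccccc1)c1ccccc1 | starting material
8 | isobutyraldehyde (2-methylpropanal) | CC(C)C=O | starting material
9 | (1R*,2S*)-1-(diphenylphosphoryl)-1-methoxy-3-methylbutan-2-ol (racemic; one enantiomer drawn) | CO[C@@H](P(=O)(c1ccccc1)c1ccccc1)[C@H](O)C(C)C | intermediate
10 | (E)-1-methoxy-3-methylbut-1-ene | CO/C=C/C(C)C | intermediate
11 | (E)-O-aryl oxocarbenium ion from 6 by loss of acetate (ion pair with the chiral anion, not isolated) | CC(C)CC(=O)c1c(O)cc(/[O+]=C/c2c(OC)c(C=O)c(OC)c(C=O)c2OC)cc1O | intermediate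
12 | 1-[(2R,3R)-2-(3,5-diformyl-2,4,6-trimethoxyphenyl)-5,7-dihydroxy-4-methoxy-3-(propan-2-yl)-3,4-dihydro-2H-chromen-6-yl]-3-methylbutan-1-one (2,3-trans; C4 epimers) | CC(C)CC(=O)c1c(O)cc2c(c1O)C(OC)[C@@H](C(C)C)[C@H](c1c(OC)c(C=O)c(OC)c(C=O)c1OC)O2 | intermediate
13 | 1-[(2R,3S)-2-(3,5-diformyl-2,4,6-trimethoxyphenyl)-5,7-dihydroxy-3-(propan-2-yl)-3,4-dihydro-2H-chromen-6-yl]-3-methylbutan-1-one | CC(C)CC(=O)c1c(O)cc2c(c1O)C[C@@H](C(C)C)[C@H](c1c(OC)c(C=O)c(OC)c(C=O)c1OC)O2 | intermediate
14 | 5-[(2R,3S)-5,7-dihydroxy-6-(3-methylbutanoyl)-3-(propan-2-yl)-3,4-dihydro-2H-chromen-2-yl]-2,4,6-trihydroxybenzene-1,3-dicarbaldehyde | CC(C)CC(=O)c1c(O)cc2c(c1O)C[C@@H](C(C)C)[C@H](c1c(O)c(C=O)c(O)c(C=O)c1O)O2 | target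

**Step count**

Total: 7 steps. Longest linear sequence: 5 steps (steps 1, 2, 5, 6, 7).

**Steps most likely to fail**

Step 5 (key step, new method).
- What may go wrong: the chiral acid may protonate the enol ether faster than it ionises 6, which would lead to enol ether oligomerisation and stray C-alkylation of ring A. The ion pair may discriminate the two faces of the cation poorly, or the addition may go through an open, stepwise path that erodes the trans relationship. The C4 methyl ether of the product may re-ionise and react on with the enol ether.
- Fallback (known chemistry), setting out from 4 and 3 and rejoining at 13, so that steps 5 and 6 are bypassed: a Julia–Kocienski olefination of 4 (used in excess) with 5-(2-methylpropane-1-sulfonyl)-1-phenyl-1H-tetrazole and KHMDS gives the styrene 2,4,6-trimethoxy-5-[(E)-3-methylbut-1-en-1-yl]benzene-1,3-dicarbaldehyde F1. Heating 3 with paraformaldehyde and NaOAc in AcOH in the presence of F1 generates the ortho-quinone methide 3,5-dihydroxy-6-methylidene-4-(3-methylbutanoyl)cyclohexa-2,4-dien-1-one F2. Its inverse-demand hetero-Diels–Alder reaction with F1, suprafacial on the E-alkene and with oxygen bonding to the benzylic carbon, gives the racemic trans-chroman rac-(2R*,3S*)-1-[2-(3,5-diformyl-2,4,6-trimethoxyphenyl)-5,7-dihydroxy-3-(propan-2-yl)-3,4-dihydro-2H-chromen-6-yl]-3-methylbutan-1-one F3, which is separated from the 8-acyl regioisomer. Preparative HPLC on a chiral stationary phase then delivers the (2R,3S) enantiomer, which is 13.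

Step 2.
- What may go wrong: activation of more than one formyl group, acetyl transfer from the α-bromo ester or from residual acetyl bromide to the phenoxide, and alkylation at an ortho oxygen or at a ring carbon of 3.
- Fallback, setting out from 4 and rejoining at 5: acetic anhydride with a catalytic Lewis acid (Bi(OTf)3, MeCN) converts one formyl group of 4 into the acylal (3,5-diformyl-2,4,6-trimethoxyphenyl)methanediyl diacetate F4, which is stable and is purified by chromatography. Bromotrimethylsilane with catalytic ZnBr2 then exchanges one acetate for bromide, as with anomeric acetates, and gives 5 free of bis-activated material and of acyl bromide. 5 is used as in step 2 with the preformed monocaesium phenoxide of 3.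

Step 7.
- What may go wrong: incomplete cleavage of the third methyl ether once both formyl groups are tied up as boron chelates, and Lewis-acid ionisation of the benzylic C2–O1 bond once the ortho phenols of ring B are free, with ring opening and loss of the trans configuration.
- Fallback, setting out from 13 and arriving at 14: the ether cleavage is changed from electrophilic activation at oxygen to nucleophilic attack at the methyl carbon. Lithium propane-1-thiolate in DMF at 80 °C demethylates by SN2, since each methoxy group is ortho or para to a formyl group and the phenoxide is a good leaving group; under these basic conditions the C2–O1 bond cannot ionise. No new isolated compound is involved.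

**Further compounds**

F1 | step 5 | 2,4,6-trimethoxy-5-[(E)-3-methylbut-1-en-1-yl]benzene-1,3-dicarbaldehyde | CC(C)/C=C/c1c(OC)c(C=O)c(OC)c(C=O)c1OC
F2 | step 5 | 3,5-dihydroxy-6-methylidene-4-(3-methylbutanoyl)cyclohexa-2,4-dien-1-one | CC(C)CC(=O)C1=C(O)C(=C)C(=O)C=C1O
F3 | step 5 | rac-(2R*,3S*)-1-[2-(3,5-diformyl-2,4,6-trimethoxyphenyl)-5,7-dihydroxy-3-(propan-2-yl)-3,4-dihydro-2H-chromen-6-yl]-3-methylbutan-1-one (both enantiomers) | CC(C)CC(=O)c1c(O)cc2c(c1O)C[C@@H](C(C)C)[C@H](c1c(OC)c(C=O)c(OC)c(C=O)c1OC)O2.CC(C)CC(=O)c1c(O)cc2c(c1O)C[C@H](C(C)C)[C@@H](c1c(OC)c(C=O)c(OC)c(C=O)c1OC)O2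
F4 | step 2 | (3,5-diformyl-2,4,6-trimethoxyphenyl)methanediyl diacetate | CC(=O)OC(OC(C)=O)c1c(OC)c(C=O)c(OC)c(C=O)c1OC
F0 | step 7 | none | none
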